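**Plan**

- Retrosynthesis: ring C is opened at O1–C2 (back to an α,β-epoxy ketone, then to the Cα=Cβ alkene of a 2′-hydroxychalcone). Ring A is then removed by cutting C4–C4a and O1–C8a together, leaving a ring B acrylic acid and an aryne. The methylcyclohexene is cut at C3″–C4″ and C5″–C6″ into a 2′-hydroxychalcone and an aryl diene.
- Forward order: the cyclohexene ring is made first (Diels–Alder), ring A is joined to the ring B side chain by aryne insertion into the acid, and ring C is closed last by epoxide opening.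
- Enabling feature: in ring A the C4 acyl carbon sits on C4a and O1 on the neighbouring C8a. This ortho C-acyl/oxygen pair is what an aryne takes up from a carboxylate in one operation. C5 is unsubstituted, so a chlorine can be carried there to steer the addition and be removed later.
- Stereochemistry: C3″, C4″ and C5″ come from an exo Diels–Alder reaction under a chiral borate (C4″ is also the thermodynamic, all-equatorial epimer). C3 comes from a ligand-controlled epoxidation and C2 from inversion at the benzylic epoxide carbon.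
- Numbering: flavanonol atoms O1–C8a and rings A, B, C as usual; cyclohexene C1″ (methyl), C2″ (=CH), C3″ (ring B), C4″ (aroyl), C5″ (aryl), C6″ (CH2). MOM = methoxymethyl.

Key step: step 17

Assumption: (S)-VANOL (step 10) and (S)-BINOL (step 19) are taken as the ligand enantiomers that give the configurations drawn, by analogy with simpler 2′-hydroxychalcone cycloadditions and with chalcone epoxidation; if either sense proves opposite, the (R) ligand is used.

**Route**

Step 1
Reactants: 1 2,4-dihydroxyacetophenone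
Product: 2 1-[2-hydroxy-4-(methoxymethoxy)phenyl]ethan-1-one
Conditions: MOMCl (1.1 equiv), K2CO3, acetone, 0 °C to rt
Reagents that add atoms: chloromethyl methyl ether, COCCl
Why: Williamson-type O-alkylation goes to the 4-hydroxyl only, because the 2-hydroxyl is tied up in a hydrogen bond to the ketone and is not alkylated under carbonate at room temperature.

Step 2
Reactants: 3 2,4-dihydroxybenzaldehyde
Product: 4 2,4-bis(methoxymethoxy)benzaldehyde
Conditions: NaH, DMF, 0 °C; MOMCl, 0 °C to rt
Reagents that add atoms: chloromethyl methyl ether, COCCl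
Why: Double O-alkylation of the sodium bis-phenoxide, the stronger base bringing the chelated 2-hydroxyl to reaction as well.

Step 3
Reactants: 2 1-[2-hydroxy-4-(methoxymethoxy)phenyl]ethan-1-one; 4 2,4-bis(methoxymethoxy)benzaldehyde
Product: 5 2′-hydroxychalcone dienophile
Conditions: KOH, EtOH/H2O, 0 °C to rt
Reagents that add atoms: none
Why: Claisen–Schmidt condensation, in which the acetophenone enolate adds to the non-enolisable aldehyde and E1cB loss of water gives the conjugated E enone while the aryl acetals are inert to hydroxide.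

Step 4
Reactants: 6 resorcinol
Product: 7 1,3-bis(methoxymethoxy)benzene
Conditions: NaH, DMF, 0 °C; MOMCl, 0 °C to rt
Reagents that add atoms: chloromethyl methyl ether, COCCl
Why: Double Williamson-type O-alkylation of the bis-phenoxide, which also installs the two directing groups for step 5.

Step 5
Reactants: 7 1,3-bis(methoxymethoxy)benzene
Product: 9 2,6-bis(methoxymethoxy)benzaldehyde, via aryllithium 8 (not isolated)
Conditions: n-BuLi, THF, 0 °C; DMF, 0 °C to rt; H2O
Reagents that add atoms: N,N-dimethylformamide, CN(C)C=O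
Why: Directed ortho-metalation removes the C2 proton that is flanked and coordinated by both acetal oxygens, and the aryllithium is formylated by DMF.

Step 6
Reactants: 9 2,6-bis(methoxymethoxy)benzaldehyde
Product: 10 3-bromo-2,6-bis(methoxymethoxy)benzaldehyde
Conditions: NBS (1.05 equiv), MeCN, 0 °C to rt
Reagents that add atoms: N-bromosuccinimide, O=C1CCC(=O)N1Br
Why: Electrophilic aromatic bromination takes C3, which is ortho to one acetal oxygen and para to the other, whereas C4 is meta to both donors and para to the formyl group, and one equivalent of NBS keeps it at monobromination.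

Step 7
Reactants: 10 3-bromo-2,6-bis(methoxymethoxy)benzaldehyde; 11 methyl acrylate
Product: 12 methyl (E)-3-[3-formyl-2,4-bis(methoxymethoxy)phenyl]prop-2-enoate
Conditions: Pd(OAc)2 (5 mol %), P(o-tol)3, NaOAc, DMF, 110 °C
Reagents that add atoms: none
Why: Heck reaction, in which oxidative addition of the aryl bromide, syn insertion of the acrylate and syn β-hydride elimination give the E cinnamate while the aldehyde and the acetals are tolerated.

Step 8
Reactants: 12 methyl (E)-3-[3-formyl-2,4-bis(methoxymethoxy)phenyl]prop-2-enoate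
Product: 13 aryl enone (E-3-oxobut-1-enyl group on ring B)
Conditions: Ph3P=CHC(O)CH3, toluene, 100 °C
Reagents that add atoms: 1-(triphenyl-λ5-phosphanylidene)propan-2-one, CC(=O)C=P(c1ccccc1)(c1ccccc1)c1ccccc1
Why: Wittig reaction of the stabilised ylide takes place only at the aldehyde and, as stabilised ylides do, gives the E enone.

Step 9
Reactants: 13 aryl enone
Product: 14 aryl diene (E-3-methylbuta-1,3-dienyl group on ring B)
Conditions: Ph3PCH3Br, KOt-Bu, THF, 0 °C; then 13, 0 °C to rt
Reagents that add atoms: methyltriphenylphosphonium bromide, C[P+](c1ccccc1)(c1ccccc1)c1ccccc1.[Br-]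
Why: Wittig methylenation, in which the unstabilised ylide adds 1,2 to the methyl ketone much faster than to the ester and turns it into the isopropenyl group without touching the two E alkenes.

Step 10
Reactants: 5 2′-hydroxychalcone dienophile; 14 aryl diene
Product: 15 exo cycloadduct (methyl ester, 2-hydroxyaroyl group)
Conditions: chiral borate catalyst preformed from (S)-VANOL [(S)-3,3′-diphenyl-2,2′-binaphthalene-1,1′-diol], BH3·THF and AcOH (30 mol % each), THF, rt
Reagents that add atoms: none
Why: Diels–Alder reaction of the boron-chelated 2′-hydroxychalcone, in which binding of the phenoxide and the carbonyl oxygen to the VANOL borate activates the enone and shields one face, the 1-aryl and 3-methyl groups of the diene direct the regiochemistry, the E alkene fixes C4″/C5″ trans, and the exo approach (expected to be favoured by the clash between the borate and the twisted, di-ortho-substituted aryl group of the diene) sets C3″ trans to the aroyl group, so that C3″, C4″ and C5″ are fixed as R, R and S, material from the endo approach being removed by chromatography.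

Step 11
Reactants: 15 exo cycloadduct
Product: 16 fully MOM-protected methyl ester
Conditions: MOMCl, K2CO3, acetone, 50 °C
Reagents that add atoms: chloromethyl methyl ether, COCCl
Why: O-alkylation of the last free, ketone-chelated phenol, which would otherwise be arylated by the aryne in step 17, under warm carbonate that cannot harm C4″ because it is already the more stable epimer.

Step 12
Reactants: 16 fully MOM-protected methyl ester
Product: 17 ring B (E)-acrylic acid
Conditions: LiOH·H2O, THF/MeOH/H2O, rt; then 0.5 M HCl to pH 4, 0 °C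
Reagents that add atoms: lithium hydroxide, [Li+].[OH-]
Why: Saponification of the methyl ester by addition–elimination at the acyl carbon, followed by a cold acidification that is too mild to cleave the aryl acetals.

Step 13
Reactants: 18 5-chlororesorcinol
Product: 19 4-bromo-5-chlorobenzene-1,3-diol
Conditions: NBS (1.0 equiv), MeCN, −20 to 0 °C
Reagents that add atoms: N-bromosuccinimide, O=C1CCC(=O)N1Br
Why: Electrophilic bromination of the resorcinol goes para to one hydroxyl and ortho to the other rather than to the more hindered position between the two hydroxyls, and because C4 and C6 are equivalent a single monobromide results.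

Step 14
Reactants: 19 4-bromo-5-chlorobenzene-1,3-diol
Product: 20 bis(trimethylsilyl) ether
Conditions: HMDS, THF, 65 °C; concentrate
Reagents that add atoms: hexamethyldisilazane, C[Si](C)(C)N[Si](C)(C)C
Why: Silylation of both phenols with HMDS, ammonia being the only by-product, installs the silyl group that is to migrate and masks the second phenol during the lithiation.

Step 15
Reactants: 20 bis(trimethylsilyl) ether
Product: 24 3-chloro-5-hydroxy-2-(trimethylsilyl)phenyl trifluoromethanesulfonate, via aryllithium 21 (not isolated), via lithium phenolate 22 (not isolated), via silyloxy triflate 23 (not isolated)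
Conditions: n-BuLi, THF, −100 to −78 °C; Tf2O, −78 °C; then NaHCO3, MeOH/H2O, 0 °C
Reagents that add atoms: trifluoromethanesulfonic anhydride, O=S(=O)(OS(=O)(=O)C(F)(F)F)C(F)(F)F
Why: Bromine–lithium exchange gives the aryllithium, whose 1,3 O-to-C silyl shift (retro-Brook rearrangement) is expected to be faster at this temperature than loss of LiCl, the resulting phenolate is triflated in the same flask, and the remaining, very labile phenolic silyl ether is hydrolysed in the bicarbonate work-up.

Step 16
Reactants: 24 3-chloro-5-hydroxy-2-(trimethylsilyl)phenyl trifluoromethanesulfonate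
Product: 25 3-chloro-5-(methoxymethoxy)-2-(trimethylsilyl)phenyl trifluoromethanesulfonate
Conditions: MOMCl, K2CO3, acetone, 0 °C to rt
Reagents that add atoms: chloromethyl methyl ether, COCCl
Why: Williamson-type O-alkylation of the unhindered phenol under carbonate, which does not disturb the silyl triflate because elimination to the aryne needs fluoride.

Step 17
Reactants: 17 ring B (E)-acrylic acid; 25 3-chloro-5-(methoxymethoxy)-2-(trimethylsilyl)phenyl trifluoromethanesulfonate
Product: 27 2′-hydroxychalcone with chlorine on the future C5, via aryne 26 (not isolated)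
Conditions: CsF (4 equiv), 25 (1.5 equiv), THF, 125 °C, sealed tube
Reagents that add atoms: none
Why: Fluoride attacks the silicon of 25 and triflate leaves, giving aryne 26; the cesium carboxylate of 17 adds through oxygen to the aryne carbon remote from chlorine (future C8a), and the aryl anion that develops on C4a, next to the C–Cl bond, attacks the ester carbonyl through a four-membered transition state whose collapse moves the acyl group from oxygen to carbon and frees the phenoxide. The closest known reaction type is the formal insertion of arynes into the C–O bond of carboxylic acids (O-arylation followed by an anionic Fries-type 1,3-acyl shift), which gives ortho-hydroxyaryl ketones, also from α,β-unsaturated acids. The O1–C8a and C4–C4a bonds form in one operation; no ring is closed and no stereocenter is created. The step needs regioselectivity, which the chlorine secures by distorting and polarising the aryne so that the nucleophile enters at the distal carbon and the negative charge builds up next to the halogen, an effect that outweighs the weaker opposite bias of the 5-methoxymethoxy group. It also needs C-acylation to beat protonation of the aryl anion, which the high temperature in THF favours, and it needs the substrate to stand hot fluoride: all phenols are capped as acetals, the E alkene is not touched, and C4″, the only epimerisable center, is already the all-equatorial epimer.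

Step 18
Reactants: 27 2′-hydroxychalcone with chlorine on the future C5
Product: 28 2′-O-triisopropylsilyl chalcone
Conditions: NaH (1.05 equiv), THF, 0 °C; TIPSCl, 0 °C to rt
Reagents that add atoms: chlorotri(propan-2-yl)silane, CC(C)[Si](Cl)(C(C)C)C(C)C
Why: O-silylation of the sodium phenoxide, which in an aprotic medium stays open-chain rather than adding to the enone, gives a bulky silyl ether that blocks oxa-Michael closure and withstands the peroxide of step 19.

Step 19
Reactants: 28 2′-O-triisopropylsilyl chalcone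
Product: 29 (αR,βS)-epoxy ketone
Conditions: La(O-i-Pr)3 (10 mol %), (S)-BINOL (10 mol %), Ph3As=O (10 mol %), TBHP (decane), 4 Å MS, THF, rt
Reagents that add atoms: tert-butyl hydroperoxide, CC(C)(C)OO
Why: Nucleophilic (Weitz–Scheffer-type) epoxidation by a lanthanum tert-butylperoxide held in the (S)-BINOL/Ph3As=O complex, in which conjugate addition of the peroxide to one face of the carbonyl-bound enone and ring closure set Cα as R and Cβ as S, the trans relationship follows from the E alkene, and the isolated trisubstituted alkene and the saturated ketone do not react.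

Step 20
Reactants: 29 (αR,βS)-epoxy ketone
Product: 31 5-chloroflavanonol (hepta-MOM), via epoxy phenol 30 (not isolated)
Conditions: Bu4NF, AcOH, THF, 0 °C to rt
Reagents that add atoms: none
Why: Fluoride cleaves the Si–O bond and the liberated phenol opens the epoxide at the benzylic carbon, which the two oxygen donors of ring B activate, in a 6-endo SN2 displacement, so that C2 is formed with inversion (R) while C3 keeps the Cα configuration (R) to give the 2,3-trans flavanonol, acetic acid keeping the medium from becoming basic enough to epimerise it.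

Step 21
Reactants: 31 5-chloroflavanonol (hepta-MOM)
Product: 32 hepta-MOM guangsangon K
Conditions: Pd(OAc)2 (5 mol %), P(t-Bu)3 (10 mol %), HCOONa, DMF, 80 °C
Reagents that add atoms: none
Why: Palladium-catalysed transfer hydrodechlorination, in which the zerovalent palladium–phosphine complex inserts into the C5–Cl bond activated by the ortho carbonyl, formate replaces chloride and loses CO2 to give an aryl palladium hydride, and reductive elimination forms the C5–H bond without touching the alkene, the ketones or the acetals.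

Step 22
Reactants: 32 hepta-MOM guangsangon K
Product: 33 guangsangon K
Conditions: HCl (1 M in MeOH), THF, 40 °C
Reagents that add atoms: none
Why: Acid-catalysed acetal exchange with methanol removes all seven methoxymethyl groups as dimethoxymethane, no bond to a stereocenter being broken and both the 2,3-trans flavanonol and the all-equatorial cyclohexene being the stable epimers.

**Compound list**

1 | 2,4-dihydroxyacetophenone | CC(=O)c1ccc(O)cc1O | starting material
2 | 1-[2-hydroxy-4-(methoxymethoxy)phenyl]ethan-1-one | CC(=O)c1ccc(OCOC)cc1O | intermediate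
3 | 2,4-dihydroxybenzaldehyde | O=Cc1ccc(O)cc1O | starting material
4 | 2,4-bis(methoxymethoxy)benzaldehyde | COCOc1ccc(C=O)c(OCOC)c1 | intermediate
5 | (2E)-3-[2,4-bis(methoxymethoxy)phenyl]-1-[2-hydroxy-4-(methoxymethoxy)phenyl]prop-2-en-1-one | COCOc1ccc(C(=O)/C=C/c2ccc(OCOC)cc2OCOC)c(O)c1 | intermediate
6 | resorcinol (benzene-1,3-diol) | Oc1cccc(O)c1 | starting material
7 | 1,3-bis(methoxymethoxy)benzene | COCOc1cccc(OCOC)c1 | intermediate
8 | [2,6-bis(methoxymethoxy)phenyl]lithium | [Li]c1c(OCOC)cccc1OCOC | intermediate (not isolated)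
9 | 2,6-bis(methoxymethoxy)benzaldehyde | COCOc1cccc(OCOC)c1C=O | intermediate
10 | 3-bromo-2,6-bis(methoxymethoxy)benzaldehyde | COCOc1ccc(Br)c(OCOC)c1C=O | intermediate
11 | methyl acrylate | C=CC(=O)OC | starting material
12 | methyl (2E)-3-[3-formyl-2,4-bis(methoxymethoxy)phenyl]prop-2-enoate | COCOc1ccc(/C=C/C(=O)OC)c(OCOC)c1C=O | intermediate
13 | methyl (2E)-3-{2,4-bis(methoxymethoxy)-3-[(1E)-3-oxobut-1-en-1-yl]phenyl}prop-2-enoate | COCOc1ccc(/C=C/C(=O)OC)c(OCOC)c1/C=C/C(C)=O | intermediate
14 | methyl (2E)-3-{2,4-bis(methoxymethoxy)-3-[(1E)-3-methylbuta-1,3-dien-1-yl]phenyl}prop-2-enoate | COCOc1ccc(/C=C/C(=O)OC)c(OCOC)c1/C=C/C(C)=C | intermediate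
15 | methyl (2E)-3-{3-[(1R,5S,6R)-5-[2,4-bis(methoxymethoxy)phenyl]-6-[2-hydroxy-4-(methoxymethoxy)benzoyl]-3-methylcyclohex-2-en-1-yl]-2,4-bis(methoxymethoxy)phenyl}prop-2-enoate | CC1=C[C@@H](c2c(OCOC)ccc(/C=C/C(=O)OC)c2OCOC)[C@H](C(=O)c2ccc(OCOC)cc2O)[C@@H](c2ccc(OCOC)cc2OCOC)C1 | intermediate
16 | methyl (2E)-3-{3-[(1R,5S,6R)-6-[2,4-bis(methoxymethoxy)benzoyl]-5-[2,4-bis(methoxymethoxy)phenyl]-3-methylcyclohex-2-en-1-yl]-2,4-bis(methoxymethoxy)phenyl}prop-2-enoate | CC1=C[C@@H](c2c(OCOC)ccc(/C=C/C(=O)OC)c2OCOC)[C@H](C(=O)c2ccc(OCOC)cc2OCOC)[C@@H](c2ccc(OCOC)cc2OCOC)C1 | intermediate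
17 | (2E)-3-{3-[(1R,5S,6R)-6-[2,4-bis(methoxymethoxy)benzoyl]-5-[2,4-bis(methoxymethoxy)phenyl]-3-methylcyclohex-2-en-1-yl]-2,4-bis(methoxymethoxy)phenyl}prop-2-enoic acid | CC1=C[C@@H](c2c(OCOC)ccc(/C=C/C(=O)O)c2OCOC)[C@H](C(=O)c2ccc(OCOC)cc2OCOC)[C@@H](c2ccc(OCOC)cc2OCOC)C1 | intermediate
18 | 5-chlororesorcinol (5-chlorobenzene-1,3-diol) | Oc1cc(O)cc(Cl)c1 | starting material
19 | 4-bromo-5-chlorobenzene-1,3-diol | Oc1cc(O)c(Br)c(Cl)c1 | intermediate
20 | [(4-bromo-5-chloro-1,3-phenylene)bis(oxy)]bis(trimethylsilane) | C[Si](C)(C)Oc1cc(O[Si](C)(C)C)c(Br)c(Cl)c1 | intermediate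
21 | {2-chloro-4,6-bis[(trimethylsilyl)oxy]phenyl}lithium | C[Si](C)(C)Oc1cc(O[Si](C)(C)C)c([Li])c(Cl)c1 | intermediate (not isolated)
22 | lithium 3-chloro-2-(trimethylsilyl)-5-[(trimethylsilyl)oxy]phenolate | [Li+].[O-]c1cc(O[Si](C)(C)C)cc(Cl)c1[Si](C)(C)C | intermediate (not isolated)
23 | 3-chloro-2-(trimethylsilyl)-5-[(trimethylsilyl)oxy]phenyl trifluoromethanesulfonate | C[Si](C)(C)Oc1cc(Cl)c([Si](C)(C)C)c(OS(=O)(=O)C(F)(F)F)c1 | intermediate (not isolated)
24 | 3-chloro-5-hydroxy-2-(trimethylsilyl)phenyl trifluoromethanesulfonate | Oc1cc(Cl)c([Si](C)(C)C)c(OS(=O)(=O)C(F)(F)F)c1 | intermediate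
25 | 3-chloro-5-(methoxymethoxy)-2-(trimethylsilyl)phenyl trifluoromethanesulfonate | COCOc1cc(Cl)c([Si](C)(C)C)c(OS(=O)(=O)C(F)(F)F)c1 | intermediate
26 | 3-chloro-5-(methoxymethoxy)benzyne | COCOC1=CC#CC(Cl)=C1 | intermediate (not isolated)
27 | (2E)-3-{3-[(1R,5S,6R)-6-[2,4-bis(methoxymethoxy)benzoyl]-5-[2,4-bis(methoxymethoxy)phenyl]-3-methylcyclohex-2-en-1-yl]-2,4-bis(methoxymethoxy)phenyl}-1-[2-chloro-6-hydroxy-4-(methoxymethoxy)phenyl]prop-2-en-1-one | CC1=C[C@@H](c2c(OCOC)ccc(/C=C/C(=O)c3c(Cl)cc(OCOC)cc3O)c2OCOC)[C@H](C(=O)c2ccc(OCOC)cc2OCOC)[C@@H](c2ccc(OCOC)cc2OCOC)C1 | intermediate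
28 | (2E)-3-{3-[(1R,5S,6R)-6-[2,4-bis(methoxymethoxy)benzoyl]-5-[2,4-bis(methoxymethoxy)phenyl]-3-methylcyclohex-2-en-1-yl]-2,4-bis(methoxymethoxy)phenyl}-1-[2-chloro-4-(methoxymethoxy)-6-{[tri(propan-2-yl)silyl]oxy}phenyl]prop-2-en-1-one | CC1=C[C@@H](c2c(OCOC)ccc(/C=C/C(=O)c3c(Cl)cc(OCOC)cc3O[Si](C(C)C)(C(C)C)C(C)C)c2OCOC)[C@H](C(=O)c2ccc(OCOC)cc2OCOC)[C@@H](c2ccc(OCOC)cc2OCOC)C1 | intermediate
29 | [(2R,3S)-3-{3-[(1R,5S,6R)-6-[2,4-bis(methoxymethoxy)benzoyl]-5-[2,4-bis(methoxymethoxy)phenyl]-3-methylcyclohex-2-en-1-yl]-2,4-bis(methoxymethoxy)phenyl}oxiran-2-yl][2-chloro-4-(methoxymethoxy)-6-{[tri(propan-2-yl)silyl]oxy}phenyl]methanone | CC1=C[C@@H](c2c(OCOC)ccc([C@@H]3O[C@H]3C(=O)c4c(Cl)cc(OCOC)cc4O[Si](C(C)C)(C(C)C)C(C)C)c2OCOC)[C@H](C(=O)c2ccc(OCOC)cc2OCOC)[C@@H](c2ccc(OCOC)cc2OCOC)C1 | intermediate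
30 | [(2R,3S)-3-{3-[(1R,5S,6R)-6-[2,4-bis(methoxymethoxy)benzoyl]-5-[2,4-bis(methoxymethoxy)phenyl]-3-methylcyclohex-2-en-1-yl]-2,4-bis(methoxymethoxy)phenyl}oxiran-2-yl][2-chloro-6-hydroxy-4-(methoxymethoxy)phenyl]methanone | CC1=C[C@@H](c2c(OCOC)ccc([C@@H]3O[C@H]3C(=O)c4c(Cl)cc(OCOC)cc4O)c2OCOC)[C@H](C(=O)c2ccc(OCOC)cc2OCOC)[C@@H](c2ccc(OCOC)cc2OCOC)C1 | intermediate (not isolated)
31 | (2R,3R)-2-{3-[(1R,5S,6R)-6-[2,4-bis(methoxymethoxy)benzoyl]-5-[2,4-bis(methoxymethoxy)phenyl]-3-methylcyclohex-2-en-1-yl]-2,4-bis(methoxymethoxy)phenyl}-5-chloro-3-hydroxy-7-(methoxymethoxy)-2,3-dihydro-4H-chromen-4-one | CC1=C[C@@H](c2c(OCOC)ccc([C@H]3Oc4cc(OCOC)cc(Cl)c4C(=O)[C@@H]3O)c2OCOC)[C@H](C(=O)c2ccc(OCOC)cc2OCOC)[C@@H](c2ccc(OCOC)cc2OCOC)C1 | intermediate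
32 | (2R,3R)-2-{3-[(1R,5S,6R)-6-[2,4-bis(methoxymethoxy)benzoyl]-5-[2,4-bis(methoxymethoxy)phenyl]-3-methylcyclohex-2-en-1-yl]-2,4-bis(methoxymethoxy)phenyl}-3-hydroxy-7-(methoxymethoxy)-2,3-dihydro-4H-chromen-4-one | CC1=C[C@@H](c2c(OCOC)ccc([C@H]3Oc4cc(OCOC)ccc4C(=O)[C@@H]3O)c2OCOC)[C@H](C(=O)c2ccc(OCOC)cc2OCOC)[C@@H](c2ccc(OCOC)cc2OCOC)C1 | intermediate
33 | guangsangon K, (2R,3R)-2-{3-[(1R,5S,6R)-6-(2,4-dihydroxybenzoyl)-5-(2,4-dihydroxyphenyl)-3-methylcyclohex-2-en-1-yl]-2,4-dihydroxyphenyl}-3,7-dihydroxy-2,3-dihydro-4H-chromen-4-one | CC1=C[C@@H](c2c(O)ccc([C@H]3Oc4cc(O)ccc4C(=O)[C@@H]3O)c2O)[C@H](C(=O)c2ccc(O)cc2O)[C@@H](c2ccc(O)cc2O)C1 | target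

**Step count**

Total: 22 steps. Longest linear sequence: 15 steps (steps 4–12 and 17–22, from resorcinol).

**Steps most likely to fail**

1. Step 17 (aryne insertion). Proton transfer to the aryl anion may outrun the 1,3-acyl shift, so that only O-arylation takes place. The phenoxide formed may also add to its own enone (oxa-Michael closure), which would remove the alkene needed for step 19.
Fallback, setting out from 17 and 7 and returning at 33: the C4–C4a bond is made by cross-coupling instead, in the chlorine-free series. Acid 17 is condensed with thiophenol (EDC·HCl, DMAP, CH2Cl2) to the S-phenyl thioester F1. Bromination of 7 with NBS gives 1-bromo-2,4-bis(methoxymethoxy)benzene F2, and bromine–lithium exchange followed by B(O-i-Pr)3 and aqueous work-up gives [2,4-bis(methoxymethoxy)phenyl]boronic acid F3. Liebeskind–Srogl coupling of F1 with F3 (Pd2(dba)3, tri(2-furyl)phosphine, copper thiophene-2-carboxylate Cu(O2CC4H3S), THF, 50 °C) is neutral and leaves the core ketone alone; it should give the octakis-MOM chalcone F4. Epoxidation as in step 19 gives the (αR,βS)-epoxy ketone F5. HCl in MeOH then removes all eight acetals and lets the freed 2′-phenol open the epoxide at the benzylic carbon, which gives 33 directly.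

2. Step 10 (Diels–Alder). The borate may discriminate the enone faces poorly with two ortho-substituted partners, or the endo approach may dominate.
Fallback, setting out from 5 and 14 and returning at 15: resolution replaces asymmetric induction. The cycloaddition is run with the achiral borate chelate formed from 5 and BH3·THF alone, the racemic exo adduct F6 is purified, and 15 is obtained from it by preparative HPLC on a chiral stationary phase. This does not raise the exo share, so throughput at this stage would be the cost.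

3. Step 20 (ring C closure). Under the steric influence of the neighbouring chlorine the phenoxide may attack Cα instead (5-exo closure), or the basic medium may epimerise the flavanonol.
Fallback, setting out from 27 and returning at 33: ring C is closed under acid and the chlorine is removed last. The phenol of 27 is capped with MOMCl and NaH to give the 2′-O-MOM chalcone F7, which is epoxidised as in step 19 to the (αR,βS)-epoxy ketone F8. HCl in MeOH removes all eight acetals; under acid the epoxide opens at the benzylic carbon, stabilised by the oxygen donors of ring B, and the free phenol closes to the preferred 2,3-trans flavanonol, 5-chloroguangsangon K F9. Hydrodechlorination as in step 21 (Pd(OAc)2, P(t-Bu)3, HCOONa) then gives 33.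

**Further compounds**

F1 | step 17 | S-phenyl (2E)-3-{3-[(1R,5S,6R)-6-[2,4-bis(methoxymethoxy)benzoyl]-5-[2,4-bis(methoxymethoxy)phenyl]-3-methylcyclohex-2-en-1-yl]-2,4-bis(methoxymethoxy)phenyl}prop-2-enethioate | CC1=C[C@@H](c2c(OCOC)ccc(/C=C/C(=O)Sc3ccccc3)c2OCOC)[C@H](C(=O)c2ccc(OCOC)cc2OCOC)[C@@H](c2ccc(OCOC)cc2OCOC)C1
F2 | step 17 | 1-bromo-2,4-bis(methoxymethoxy)benzene | COCOc1ccc(Br)c(OCOC)c1
F3 | step 17 | [2,4-bis(methoxymethoxy)phenyl]boronic acid | COCOc1ccc(B(O)O)c(OCOC)c1
F4 | step 17 | (2E)-1-[2,4-bis(methoxymethoxy)phenyl]-3-{3-[(1R,5S,6R)-6-[2,4-bis(methoxymethoxy)benzoyl]-5-[2,4-bis(methoxymethoxy)phenyl]-3-methylcyclohex-2-en-1-yl]-2,4-bis(methoxymethoxy)phenyl}prop-2-en-1-one | CC1=C[C@@H](c2c(OCOC)ccc(/C=C/C(=O)c3ccc(OCOC)cc3OCOC)c2OCOC)[C@H](C(=O)c2ccc(OCOC)cc2OCOC)[C@@H](c2ccc(OCOC)cc2OCOC)C1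
F5 | step 17 | [2,4-bis(methoxymethoxy)phenyl][(2R,3S)-3-{3-[(1R,5S,6R)-6-[2,4-bis(methoxymethoxy)benzoyl]-5-[2,4-bis(methoxymethoxy)phenyl]-3-methylcyclohex-2-en-1-yl]-2,4-bis(methoxymethoxy)phenyl}oxiran-2-yl]methanone | CC1=C[C@@H](c2c(OCOC)ccc([C@@H]3O[C@H]3C(=O)c4ccc(OCOC)cc4OCOC)c2OCOC)[C@H](C(=O)c2ccc(OCOC)cc2OCOC)[C@@H](c2ccc(OCOC)cc2OCOC)C1
F6 | step 10 | racemic exo adduct (15 together with its enantiomer) | CC1=C[C@@H](c2c(OCOC)ccc(/C=C/C(=O)OC)c2OCOC)[C@H](C(=O)c2ccc(OCOC)cc2O)[C@@H](c2ccc(OCOC)cc2OCOC)C1.CC1=C[C@H](c2c(OCOC)ccc(/C=C/C(=O)OC)c2OCOC)[C@@H](C(=O)c2ccc(OCOC)cc2O)[C@H](c2ccc(OCOC)cc2OCOC)C1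
F7 | step 20 | (2E)-3-{3-[(1R,5S,6R)-6-[2,4-bis(methoxymethoxy)benzoyl]-5-[2,4-bis(methoxymethoxy)phenyl]-3-methylcyclohex-2-en-1-yl]-2,4-bis(methoxymethoxy)phenyl}-1-[2-chloro-4,6-bis(methoxymethoxy)phenyl]prop-2-en-1-one | CC1=C[C@@H](c2c(OCOC)ccc(/C=C/C(=O)c3c(Cl)cc(OCOC)cc3OCOC)c2OCOC)[C@H](C(=O)c2ccc(OCOC)cc2OCOC)[C@@H](c2ccc(OCOC)cc2OCOC)C1
F8 | step 20 | [(2R,3S)-3-{3-[(1R,5S,6R)-6-[2,4-bis(methoxymethoxy)benzoyl]-5-[2,4-bis(methoxymethoxy)phenyl]-3-methylcyclohex-2-en-1-yl]-2,4-bis(methoxymethoxy)phenyl}oxiran-2-yl][2-chloro-4,6-bis(methoxymethoxy)phenyl]methanone | CC1=C[C@@H](c2c(OCOC)ccc([C@@H]3O[C@H]3C(=O)c4c(Cl)cc(OCOC)cc4OCOC)c2OCOC)[C@H](C(=O)c2ccc(OCOC)cc2OCOC)[C@@H](c2ccc(OCOC)cc2OCOC)C1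
F9 | step 20 | 5-chloroguangsangon K, (2R,3R)-5-chloro-2-{3-[(1R,5S,6R)-6-(2,4-dihydroxybenzoyl)-5-(2,4-dihydroxyphenyl)-3-methylcyclohex-2-en-1-yl]-2,4-dihydroxyphenyl}-3,7-dihydroxy-2,3-dihydro-4H-chromen-4-one | CC1=C[C@@H](c2c(O)ccc([C@H]3Oc4cc(O)cc(Cl)c4C(=O)[C@@H]3O)c2O)[C@H](C(=O)c2ccc(O)cc2O)[C@@H](c2ccc(O)cc2O)C1
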